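The daucane is cut back to a cyclopentenyl 2-siloxydiene and a 4-siloxyvinyl diazoacetate. Their union exploits the seven-membered ring C1–C5–C6–C7–C8–C9–C10: its lone methylene C7 separates oxygenated C6 from methyl-bearing C8, and quaternary C1 neighbours oxygenated C10, the pattern left when a cis-1,2-dialkenylcyclopropane C6–C7–C8 undergoes a Cope shift. One flask should therefore form C7–C8 and C1–C10, close the cycloheptadiene and set C1 and C10. The diene comes from (S)-terpinen-4-ol, whose six-membered ring is oxygenated, cleaved and re-closed to the cyclopentane C1–C5 carrying the C4 isopropyl carbinol.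

Key step: step 13

Numbering: target carbons are C1 (quaternary, CH3), C2 (CHOH), C3 (CH2), C4 (C(OH)-isopropyl), C5 (ring-fusion CH), C6 (CH–O), C7 (CH2), C8 (C–CH3), C9 and C10 (CH–O); "daucane" means this bicyclo[5.3.0]decane with methyls on C1 and C8 and isopropyl on C4; β is the face of the C1 methyl; PMB = 4-methoxybenzyl, TES = triethylsilyl, TBS = tert-butyldimethylsilyl.

Assumption: (S)-(+)-terpinen-4-ol is used in an enantio-enriched commercial grade (upgraded if required), and Rh2(R-DOSP)4, dirhodium tetrakis[(R)-N-(4-dodecylbenzenesulfonyl)prolinate], is taken as the catalyst enantiomer matched to the substrate; this assignment rests on the usual facial model and is to be confirmed against Rh2(S-DOSP)4.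

Step 1
Reactants: 1 (S)-(+)-terpinen-4-ol
Product: 2 (5R)-5-isopropyl-2-methylcyclohex-2-ene-1,5-diol (mixture of C1 epimers)
Conditions: SeO2 (0.5 equiv), t-BuOOH (2 equiv), CH2Cl2, 0 °C → rt
Reagents that add atoms: tert-butyl hydroperoxide, CC(C)(C)OO
Why: Catalytic SeO2 allylic hydroxylation (ene reaction then [2,3]-sigmatropic shift) should attack the ring CH2 beside the more substituted alkene carbon, as p-menth-1-ene gives carvotanacetol, and the new carbinol configuration is erased in step 2.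

Step 2
Reactants: 2 (5R)-5-isopropyl-2-methylcyclohex-2-ene-1,5-diol
Product: 3 (R)-5-hydroxy-5-isopropyl-2-methylcyclohex-2-en-1-one
Conditions: MnO2 (excess), CH2Cl2, rt
Reagents that add atoms: none
Why: MnO2 oxidation is selective for the allylic secondary alcohol, so both epimers should converge on one enone while the tertiary carbinol is untouched.

Step 3
Reactants: 3 (R)-5-hydroxy-5-isopropyl-2-methylcyclohex-2-en-1-one
Product: 4 (1S,5R)-5-isopropyl-2-methylcyclohex-2-ene-1,5-diol (trans-1,3-diol)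
Conditions: Me4NBH(OAc)3, MeCN/AcOH (1:1), −30 °C
Reagents that add atoms: none
Why: Evans–Saksena reduction, in which the tertiary hydroxyl binds boron and delivers hydride intramolecularly to its own face of the β-hydroxy enone carbonyl, should give the trans (anti) 1,3-diol by 1,2-reduction.

Step 4
Reactants: 4 (1S,5R)-5-isopropyl-2-methylcyclohex-2-ene-1,5-diol
Product: 5 (1R,5S)-1-isopropyl-5-[(4-methoxybenzyl)oxy]-4-methylcyclohex-3-en-1-ol
Conditions: NaH (1.05 equiv), PMBCl, Bu4NI (cat.), THF/DMF, 0 °C → rt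
Reagents that add atoms: 4-methoxybenzyl chloride, COc1ccc(CCl)cc1
Why: Williamson etherification should alkylate the less hindered secondary allylic alkoxide in preference to the tertiary one flanked by isopropyl.

Step 5
Reactants: 5 (1R,5S)-1-isopropyl-5-[(4-methoxybenzyl)oxy]-4-methylcyclohex-3-en-1-ol
Product: 6 triethyl{[(1R,5S)-1-isopropyl-5-[(4-methoxybenzyl)oxy]-4-methylcyclohex-3-en-1-yl]oxy}silane
Conditions: TESOTf, 2,6-lutidine, CH2Cl2, 0 °C → rt
Reagents that add atoms: triethylsilyl trifluoromethanesulfonate, CC[Si](CC)(CC)OS(=O)(=O)C(F)(F)F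
Why: Silyl triflate silylation is strong enough for the hindered tertiary alcohol, and the TES ether is chosen to outlast the enol ether cleavage of step 16 yet remain removable beside a secondary TBS ether.

Step 6
Reactants: 6 triethyl{[(1R,5S)-1-isopropyl-5-[(4-methoxybenzyl)oxy]-4-methylcyclohex-3-en-1-yl]oxy}silane
Product: 8 (3S,5S)-3-isopropyl-5-[(4-methoxybenzyl)oxy]-6-oxo-3-[(triethylsilyl)oxy]heptanal, via ozonide 7 (not isolated)
Conditions: O3, CH2Cl2, Sudan Red 7B, −78 °C; then PPh3, −78 °C → rt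
Reagents that add atoms: ozone, [O-][O+]=O
Why: Ozonolysis titrated with the dye indicator should cleave the electron-rich trisubstituted alkene before the anisyl ring is attacked, and PPh3 reduces the ozonide to the 1,6-keto aldehyde without epimerising the α-alkoxy ketone.

Step 7
Reactants: 8 (3S,5S)-3-isopropyl-5-[(4-methoxybenzyl)oxy]-6-oxo-3-[(triethylsilyl)oxy]heptanal
Product: 9 (3S,5R)-5-isopropyl-3-[(4-methoxybenzyl)oxy]-2-methyl-5-[(triethylsilyl)oxy]cyclopent-1-ene-1-carbaldehyde
Conditions: piperidine (0.3 equiv), AcOH (0.3 equiv), PhMe, 4 Å MS, rt → 40 °C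
Reagents that add atoms: none
Why: Intramolecular aldol condensation under amine–acid catalysis, in which the aldehyde enamine adds 5-exo to the methyl ketone and the tertiary aldol loses water to the tetrasubstituted enal, with the mild buffered medium limiting loss of the β-silyloxy group and epimerisation at the PMB-bearing carbon.

Step 8
Reactants: 9 (3S,5R)-5-isopropyl-3-[(4-methoxybenzyl)oxy]-2-methyl-5-[(triethylsilyl)oxy]cyclopent-1-ene-1-carbaldehyde; 10 methylmagnesium bromide
Product: 11 1-{(3S,5R)-5-isopropyl-3-[(4-methoxybenzyl)oxy]-2-methyl-5-[(triethylsilyl)oxy]cyclopent-1-en-1-yl}ethan-1-ol (carbinol epimers)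
Conditions: MeMgBr, THF, −78 °C; then aq NH4Cl
Reagents that add atoms: none
Why: Grignard 1,2-addition to the hindered enal at low temperature should be clean, and the carbinol epimer mixture is inconsequential because step 9 removes that centre.

Step 9
Reactants: 11 1-{(3S,5R)-5-isopropyl-3-[(4-methoxybenzyl)oxy]-2-methyl-5-[(triethylsilyl)oxy]cyclopent-1-en-1-yl}ethan-1-ol
Product: 12 1-{(3S,5R)-5-isopropyl-3-[(4-methoxybenzyl)oxy]-2-methyl-5-[(triethylsilyl)oxy]cyclopent-1-en-1-yl}ethan-1-one
Conditions: Dess–Martin periodinane, CH2Cl2, 0 °C → rt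
Reagents that add atoms: none
Why: Dess–Martin oxidation of the allylic alcohol under near-neutral conditions should give the acetylcyclopentene without touching the PMB or TES ethers.

Step 10
Reactants: 12 1-{(3S,5R)-5-isopropyl-3-[(4-methoxybenzyl)oxy]-2-methyl-5-[(triethylsilyl)oxy]cyclopent-1-en-1-yl}ethan-1-one
Product: 13 tert-butyl[(1-{(3S,5R)-5-isopropyl-3-[(4-methoxybenzyl)oxy]-2-methyl-5-[(triethylsilyl)oxy]cyclopent-1-en-1-yl}ethenyl)oxy]dimethylsilane (2-siloxy-1,3-diene)
Conditions: TBSOTf, Et3N, CH2Cl2, −78 → 0 °C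
Reagents that add atoms: tert-butyldimethylsilyl trifluoromethanesulfonate, CC(C)(C)[Si](C)(C)OS(=O)(=O)C(F)(F)F
Why: Soft enolisation (silyl triflate/amine) silylates the ketone oxygen and removes a proton from the acetyl methyl, which should give the cross-conjugated 2-siloxydiene in preference to the hindered extended dienol ether.

Step 11
Reactants: 14 ethyl diazoacetate; 15 (tert-butyldimethylsilyloxy)acetaldehyde
Product: 16 ethyl 4-[(tert-butyldimethylsilyl)oxy]-2-diazo-3-hydroxybutanoate (racemic)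
Conditions: DBU (20 mol %), MeCN, rt
Reagents that add atoms: none
Why: DBU-catalysed aldol-type addition of the diazoacetate carbon to the aldehyde is a standard route to β-hydroxy-α-diazo esters.

Step 12
Reactants: 16 ethyl 4-[(tert-butyldimethylsilyl)oxy]-2-diazo-3-hydroxybutanoate
Product: 17 ethyl (E)-4-[(tert-butyldimethylsilyl)oxy]-2-diazobut-3-enoate
Conditions: POCl3, Et3N, CH2Cl2, 0 °C → rt; rapid filtration through Et3N-deactivated silica
Reagents that add atoms: none
Why: Dehydration of the β-hydroxy diazo ester through its dichlorophosphate (elimination with Et3N) should give the vinyl diazoacetate with the conjugated E enol ether favoured, and only the E isomer is taken on because it sets C10.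

Step 13
Reactants: 13 2-siloxy-1,3-diene; 17 ethyl (E)-4-[(tert-butyldimethylsilyl)oxy]-2-diazobut-3-enoate
Product: 19 ethyl 6,10α-bis(TBS-oxy)-4β-isopropyl-2β-(PMB-oxy)-1β-methyl-4α-(TES-oxy)bicyclo[5.3.0]deca-5,8-diene-8-carboxylate, via cis-dialkenylcyclopropane 18 (not isolated)
Conditions: 17 (1.5 equiv) added slowly to 13 and Rh2(R-DOSP)4 (1 mol %), hexanes, −40 °C → rt; then PhMe, 90 °C
Reagents that add atoms: none
Why: The divalent-rhodium donor/acceptor vinylcarbenoid from 17 adds in a concerted [2+1] step to the terminal, electron-rich C6=C7 enol ether of 13, closing cyclopropane C6–C7–C8 with the cyclopentenyl and siloxyvinyl groups cis, and on heating the C6–C8 bond breaks as C1–C10 forms in a [3,3]-sigmatropic (Cope) shift through a boat transition state that closes the seven-membered ring. The closest known reaction type is the tandem cyclopropanation/cis-divinylcyclopropane rearrangement (formal [4+3] annulation) of vinyldiazoacetates with 2-siloxy-1,3-dienes, including dienes with a fully substituted terminus. C1 and C10 are fixed relative to each other by the boat geometry: the ring-locked cyclopentene places its methyl inside and the E enol ether places its siloxy group outside, so C10–O ends trans to the C1 methyl. The face of C1 is set by the substrate, C10 bonding opposite the C2 PMB ether and the C4 isopropyl group, and Rh2(R-DOSP)4 is the enantiomer expected to give 18 directly. Chemoselectivity rests on the tetrasubstituted ring alkene and the trans-disubstituted enol ether of 17 being far less reactive than the 1,1-disubstituted enol ether, on hexanes suppressing zwitterionic [3+2] paths, and on keeping the excess of 17 small so the PMB methylene is not attacked. The vicinal siloxy and ester groups weaken the C6–C8 bond, so a trans or mis-set cyclopropane should be able to reopen and funnel through the favoured boat.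

Step 14
Reactants: 19 ethyl ester of the bicyclic diene
Product: 20 [6,10α-bis(TBS-oxy)-4β-isopropyl-2β-(PMB-oxy)-1β-methyl-4α-(TES-oxy)bicyclo[5.3.0]deca-5,8-dien-8-yl]methanol
Conditions: i-Bu2AlH (2.5 equiv), CH2Cl2, −78 °C; aq tartrate work-up
Reagents that add atoms: none
Why: i-Bu2AlH 1,2-reduction of the enoate to the primary allylic alcohol at −78 °C should leave the silyl enol ether and the silyl and PMB ethers intact.

Step 15
Reactants: 20 primary allylic alcohol
Product: 22 6,10α-bis(TBS-oxy)-2β-(PMB-oxy)-4α-(TES-oxy)-dauca-5,8-diene, via allylic mesylate 21 (not isolated)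
Conditions: MsCl, Et3N, CH2Cl2, −20 °C; then LiBHEt3, THF, −20 → 0 °C
Reagents that add atoms: none
Why: Mesylation followed by SN2 hydride displacement with LiBHEt3 should turn the primary allylic alcohol into the C8 methyl, direct attack at the unhindered CH2 being faster than SN2' attack at C9.

Step 16
Reactants: 22 6,10α-bis(TBS-oxy)-2β-(PMB-oxy)-4α-(TES-oxy)-dauca-5,8-diene
Product: 24 4α-hydroxy-10α-(TBS-oxy)-2β-(PMB-oxy)-(5βH)-dauc-8-en-6-one (cis-fused), via TES-protected ketone 23 (not isolated)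
Conditions: Bu4NF/AcOH (1:1, 1.2 equiv), THF, −78 → −40 °C; then HF·pyridine, pyridine, THF, 0 °C → rt; used at once
Reagents that add atoms: none
Why: Fluoride cleavage of the enol silyl ether then ketonisation should protonate C5 on the β face, away from the α-oriented C4 silyloxy group and the folded ring and toward the more stable cis-fused ketone in which C6 avoids the C1 methyl and C4 isopropyl; HF·pyridine then removes the tertiary TES ether in preference to the hindered secondary TBS ether without base, so neither retro-aldol cleavage nor migration of the C8=C9 alkene into conjugation is provoked.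

Step 17
Reactants: 24 4α-hydroxy-10α-(TBS-oxy)-2β-(PMB-oxy)-(5βH)-dauc-8-en-6-one
Product: 25 10α-(TBS-oxy)-2β-(PMB-oxy)-(5βH)-dauc-8-ene-4α,6β-diol
Conditions: Me4NBH(OAc)3, MeCN/AcOH (1:1), −30 → −20 °C
Reagents that add atoms: none
Why: Evans–Saksena hydroxyl-directed reduction, in which the C4 alkoxyborohydride delivers hydride to the α (concave) face of the C6 ketone, should give the 6β-alcohol anti to the C4 hydroxyl.

Step 18
Reactants: 25 10α-(TBS-oxy)-2β-(PMB-oxy)-(5βH)-dauc-8-ene-4α,6β-diol; 26 tiglic acid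
Product: 28 6β-tigloyloxy-10α-(TBS-oxy)-2β-(PMB-oxy)-(5βH)-dauc-8-en-4α-ol, via tigloyl chloride 27 (not isolated)
Conditions: 26 (1.6 equiv), (COCl)2 (1.5 equiv), DMF (cat.), CH2Cl2, 0 °C → rt; then this solution added to 25, pyridine, DMAP (cat.), CH2Cl2, 0 °C
Reagents that add atoms: none
Why: Acid chloride formation with oxalyl chloride (the acid kept in slight excess so that no oxalyl chloride remains) followed by DMAP-catalysed acylation should esterify only the secondary C6 hydroxyl because the tertiary C4 hydroxyl is inert, pyridine in place of a trialkylamine avoids vinylketene formation and deconjugation, and the E tiglate is the thermodynamic geometry so no isomerisation is expected.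

Step 19
Reactants: 28 6β-tigloyloxy-10α-(TBS-oxy)-2β-(PMB-oxy)-(5βH)-dauc-8-en-4α-ol
Product: 29 6β-tigloyloxy-2β-(PMB-oxy)-(5βH)-dauc-8-ene-4α,10α-diol
Conditions: HF·pyridine, THF, 0 °C → rt
Reagents that add atoms: none
Why: Acidic fluoride desilylation should free the allylic C10 hydroxyl while the PMB ether, the ester and the tertiary alcohol are unaffected.

Step 20
Reactants: 29 6β-tigloyloxy-2β-(PMB-oxy)-(5βH)-dauc-8-ene-4α,10α-diol
Product: 30 8α,9α-epoxy-6β-tigloyloxy-2β-(PMB-oxy)-(5βH)-daucane-4α,10α-diol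
Conditions: VO(acac)2 (5 mol %), t-BuOOH, CH2Cl2, 0 °C → rt
Reagents that add atoms: tert-butyl hydroperoxide, CC(C)(C)OO
Why: Vanadium-catalysed hydroxyl-directed epoxidation should deliver oxygen to C8=C9 on the face of the allylic C10 hydroxyl (α), as is general for cycloheptenols, while the electron-poor tiglate alkene does not react.

Step 21
Reactants: 30 8α,9α-epoxy-6β-tigloyloxy-2β-(PMB-oxy)-(5βH)-daucane-4α,10α-diol; 26 tiglic acid
Product: 32 8α,9α-epoxy-6β,10α-bis(tigloyloxy)-2β-(PMB-oxy)-(5βH)-daucan-4α-ol, via tiglic mixed anhydride 31 (not isolated)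
Conditions: 26, 2,4,6-Cl3C6H2COCl, Et3N, PhMe, rt; then 30, DMAP, 60 °C
Reagents that add atoms: none
Why: Yamaguchi esterification with DMAP at raised temperature should force acylation of the hindered neopentyl-type C10 hydroxyl, and the cis epoxy alcohol cannot undergo Payne rearrangement because its oxygen is syn to the epoxide.

Step 22
Reactants: 32 8α,9α-epoxy-6β,10α-bis(tigloyloxy)-2β-(PMB-oxy)-(5βH)-daucan-4α-ol
Product: 33 8α,9α-epoxy-6β,10α-bis(tigloyloxy)-(5βH)-daucane-2β,4α-diol (CNP0265715.1)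
Conditions: DDQ, CH2Cl2/pH 7 buffer, 0 °C → rt
Reagents that add atoms: none
Why: Oxidative PMB cleavage with DDQ in buffered wet CH2Cl2 is neutral and should spare the two tiglates, the epoxide and the tertiary alcohol while releasing the C2 hydroxyl.

Compound list

1 | (S)-(+)-terpinen-4-ol | CC1=CC[C@](O)(C(C)C)CC1 | starting material
2 | (5R)-5-isopropyl-2-methylcyclohex-2-ene-1,5-diol (C1 epimers) | CC1=CC[C@](O)(C(C)C)CC1O | intermediate
3 | (R)-5-hydroxy-5-isopropyl-2-methylcyclohex-2-en-1-one | CC1=CC[C@](O)(C(C)C)CC1=O | intermediate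
4 | (1S,5R)-5-isopropyl-2-methylcyclohex-2-ene-1,5-diol | CC1=CC[C@](O)(C(C)C)C[C@@H]1O | intermediate
5 | (1R,5S)-1-isopropyl-5-[(4-methoxybenzyl)oxy]-4-methylcyclohex-3-en-1-ol | CC1=CC[C@](O)(C(C)C)C[C@@H]1OCc1ccc(OC)cc1 | intermediate
6 | triethylsilyl ether of 5 | CC1=CC[C@](O[Si](CC)(CC)CC)(C(C)C)C[C@@H]1OCc1ccc(OC)cc1 | intermediate
7 | ozonide of 6 (not isolated) | CC12OOC(O1)C[C@](O[Si](CC)(CC)CC)(C(C)C)C[C@@H]2OCc1ccc(OC)cc1 | intermediate
8 | (3S,5S)-3-isopropyl-5-[(4-methoxybenzyl)oxy]-6-oxo-3-[(triethylsilyl)oxy]heptanal | O=CC[C@](O[Si](CC)(CC)CC)(C(C)C)C[C@H](OCc1ccc(OC)cc1)C(C)=O | intermediate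
9 | (3S,5R)-5-isopropyl-3-[(4-methoxybenzyl)oxy]-2-methyl-5-[(triethylsilyl)oxy]cyclopent-1-ene-1-carbaldehyde | O=CC1=C(C)[C@@H](OCc2ccc(OC)cc2)C[C@@]1(O[Si](CC)(CC)CC)C(C)C | intermediate
10 | methylmagnesium bromide | C[Mg]Br | starting material
11 | 1-(cyclopentenyl)ethan-1-ol from 9 (carbinol epimers) | CC(O)C1=C(C)[C@@H](OCc2ccc(OC)cc2)C[C@@]1(O[Si](CC)(CC)CC)C(C)C | intermediate
12 | 1-{(3S,5R)-5-isopropyl-3-[(4-methoxybenzyl)oxy]-2-methyl-5-[(triethylsilyl)oxy]cyclopent-1-en-1-yl}ethan-1-one | CC(=O)C1=C(C)[C@@H](OCc2ccc(OC)cc2)C[C@@]1(O[Si](CC)(CC)CC)C(C)C | intermediate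
13 | 2-(TBS-oxy)-1,3-diene (TBS enol ether of 12) | C=C(O[Si](C)(C)C(C)(C)C)C1=C(C)[C@@H](OCc2ccc(OC)cc2)C[C@@]1(O[Si](CC)(CC)CC)C(C)C | intermediate
14 | ethyl diazoacetate | CCOC(=O)C=[N+]=[N-] | starting material
15 | (tert-butyldimethylsilyloxy)acetaldehyde | O=CCO[Si](C)(C)C(C)(C)C | starting material
16 | ethyl 4-[(tert-butyldimethylsilyl)oxy]-2-diazo-3-hydroxybutanoate (racemic) | CCOC(=O)C(=[N+]=[N-])C(O)CO[Si](C)(C)C(C)(C)C | intermediate
17 | ethyl (E)-4-[(tert-butyldimethylsilyl)oxy]-2-diazobut-3-enoate | CCOC(=O)C(=[N+]=[N-])/C=C/O[Si](C)(C)C(C)(C)C | intermediate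
18 | cis-dialkenylcyclopropane: ethyl 2-(TBS-oxy)-2-(cyclopentenyl)-1-[(E)-2-(TBS-oxy)ethenyl]cyclopropane-1-carboxylate (not isolated) | CCOC(=O)[C@@]1(/C=C/O[Si](C)(C)C(C)(C)C)C[C@]1(O[Si](C)(C)C(C)(C)C)C1=C(C)[C@@H](OCc2ccc(OC)cc2)C[C@@]1(O[Si](CC)(CC)CC)C(C)C | intermediate
19 | ethyl 6,10α-bis(TBS-oxy)-4β-isopropyl-2β-(PMB-oxy)-1β-methyl-4α-(TES-oxy)bicyclo[5.3.0]deca-5,8-diene-8-carboxylate | CCOC(=O)C1=C[C@H](O[Si](C)(C)C(C)(C)C)[C@@]2(C)C(=C(O[Si](C)(C)C(C)(C)C)C1)[C@](O[Si](CC)(CC)CC)(C(C)C)C[C@@H]2OCc1ccc(OC)cc1 | intermediate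
20 | 8-(hydroxymethyl) analogue of 19 | OCC1=C[C@H](O[Si](C)(C)C(C)(C)C)[C@@]2(C)C(=C(O[Si](C)(C)C(C)(C)C)C1)[C@](O[Si](CC)(CC)CC)(C(C)C)C[C@@H]2OCc1ccc(OC)cc1 | intermediate
21 | allylic mesylate of 20 (not isolated) | CS(=O)(=O)OCC1=C[C@H](O[Si](C)(C)C(C)(C)C)[C@@]2(C)C(=C(O[Si](C)(C)C(C)(C)C)C1)[C@](O[Si](CC)(CC)CC)(C(C)C)C[C@@H]2OCc1ccc(OC)cc1 | intermediate
22 | 6,10α-bis(TBS-oxy)-2β-(PMB-oxy)-4α-(TES-oxy)-dauca-5,8-diene | CC1=C[C@H](O[Si](C)(C)C(C)(C)C)[C@@]2(C)C(=C(O[Si](C)(C)C(C)(C)C)C1)[C@](O[Si](CC)(CC)CC)(C(C)C)C[C@@H]2OCc1ccc(OC)cc1 | intermediate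
23 | 10α-(TBS-oxy)-2β-(PMB-oxy)-4α-(TES-oxy)-(5βH)-dauc-8-en-6-one (not isolated) | O=C1CC(C)=C[C@H](O[Si](C)(C)C(C)(C)C)[C@@]2(C)[C@@H]1[C@](O[Si](CC)(CC)CC)(C(C)C)C[C@@H]2OCc1ccc(OC)cc1 | intermediate
24 | 4α-hydroxy-10α-(TBS-oxy)-2β-(PMB-oxy)-(5βH)-dauc-8-en-6-one | O=C1CC(C)=C[C@H](O[Si](C)(C)C(C)(C)C)[C@@]2(C)[C@@H]1[C@](O)(C(C)C)C[C@@H]2OCc1ccc(OC)cc1 | intermediate
25 | 10α-(TBS-oxy)-2β-(PMB-oxy)-(5βH)-dauc-8-ene-4α,6β-diol | O[C@H]1CC(C)=C[C@H](O[Si](C)(C)C(C)(C)C)[C@@]2(C)[C@@H]1[C@](O)(C(C)C)C[C@@H]2OCc1ccc(OC)cc1 | intermediate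
26 | tiglic acid, (E)-2-methylbut-2-enoic acid | C/C=C(\C)C(=O)O | starting material
27 | tigloyl chloride, (E)-2-methylbut-2-enoyl chloride (not isolated) | C/C=C(\C)C(=O)Cl | intermediate
28 | 6β-tigloyloxy-10α-(TBS-oxy)-2β-(PMB-oxy)-(5βH)-dauc-8-en-4α-ol | C/C=C(\C)C(=O)O[C@H]1CC(C)=C[C@H](O[Si](C)(C)C(C)(C)C)[C@@]2(C)[C@@H]1[C@](O)(C(C)C)C[C@@H]2OCc1ccc(OC)cc1 | intermediate
29 | 6β-tigloyloxy-2β-(PMB-oxy)-(5βH)-dauc-8-ene-4α,10α-diol | C/C=C(\C)C(=O)O[C@H]1CC(C)=C[C@H](O)[C@@]2(C)[C@@H]1[C@](O)(C(C)C)C[C@@H]2OCc1ccc(OC)cc1 | intermediate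
30 | 8α,9α-epoxy-6β-tigloyloxy-2β-(PMB-oxy)-(5βH)-daucane-4α,10α-diol | C/C=C(\C)C(=O)O[C@H]1C[C@]2(C)O[C@@H]2[C@H](O)[C@@]2(C)[C@@H]1[C@](O)(C(C)C)C[C@@H]2OCc1ccc(OC)cc1 | intermediate
31 | tiglic 2,4,6-trichlorobenzoic anhydride (not isolated) | C/C=C(\C)C(=O)OC(=O)c1c(Cl)cc(Cl)cc1Cl | intermediate
32 | 8α,9α-epoxy-6β,10α-bis(tigloyloxy)-2β-(PMB-oxy)-(5βH)-daucan-4α-ol | C/C=C(\C)C(=O)O[C@H]1C[C@]2(C)O[C@@H]2[C@H](OC(=O)/C(C)=C/C)[C@@]2(C)[C@@H]1[C@](O)(C(C)C)C[C@@H]2OCc1ccc(OC)cc1 | intermediate
33 | 8α,9α-epoxy-6β,10α-bis(tigloyloxy)-(5βH)-daucane-2β,4α-diol, CNP0265715.1 | C/C=C(\C)C(=O)O[C@H]1C[C@]2(C)O[C@@H]2[C@H](OC(=O)/C(C)=C/C)[C@@]2(C)[C@@H]1[C@](O)(C(C)C)C[C@@H]2O | target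

Total step count: 22 steps. Longest linear sequence: 20 steps (steps 1–10 and 13–22 from terpinen-4-ol); the diazo ester is made in two steps (11–12).

Steps most likely to fail

Step 13. The risk is that the [3,3] shift at the fully substituted, ring-locked terminus is slow, so that on heating the donor–acceptor cyclopropane opens heterolytically (acyclic or dihydrofuran-type products) or simply epimerises before the seven-membered ring closes. The fallback reverses the order of reduction and rearrangement so that a cyclopropane without an acceptor is heated. It sets out from cyclopropane 18, isolated at or below room temperature; its ester is reduced with i-Bu2AlH at −78 °C to the cyclopropylcarbinol F1, which can no longer ionise across C6–C8 and should tolerate xylenes at 130–140 °C (base-washed glassware). At that temperature a trans isomer can still epimerise through the diradical, and the Cope shift of F1 gives allylic alcohol 20 directly, where the route is rejoined.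

Step 16. The risk is loss of discrimination among the three silyl ethers during the two-stage desilylation (premature cleavage at C10, or sluggish cleavage at C4), with long exposure degrading the β-hydroxy β,γ-unsaturated ketone. The fallback drops the differentiation of the C6 and C10 oxygens altogether. It sets out from 22: excess Bu4NF/AcOH (−78 °C → rt) removes every silyl group, the enol ether still cleaving first so that C5 is protonated as before, to give keto diol F2. Me4NBH(OAc)3 reduction, directed from the α-hydroxyls at C4 and C10, then gives triol F3. VO(acac)2/t-BuOOH epoxidation, in which the allylic C10 hydroxyl is expected to outweigh the homoallylic C6 hydroxyl, gives epoxy triol F4. A double Yamaguchi tigloylation of the two secondary hydroxyls (tiglic acid 26 by way of mixed anhydride 31, DMAP, PhMe, rt → 60 °C) gives 32, where the route is rejoined.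

Step 21. The risk is that the neopentyl-type, concave-face C10 hydroxyl beside the epoxide resists the conjugated mixed anhydride, and that forcing conditions open the epoxide or move the C6 acyl group. The fallback builds the tiglate in place instead of transferring it. It sets out from 30, which is acylated with the more electrophilic, non-conjugated 2-(diethoxyphosphoryl)propanoic acid (DCC, DMAP, CH2Cl2) to phosphonate ester F5; a Horner–Wadsworth–Emmons reaction with acetaldehyde under Masamune–Roush conditions (LiCl, DBU, MeCN) should then give the (E)-2-methylbut-2-enoate and hence 32, where the route is rejoined.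

Further compounds

F1 | step 13 | {2-(TBS-oxy)-2-(cyclopentenyl)-1-[(E)-2-(TBS-oxy)ethenyl]cyclopropyl}methanol | OC[C@@]1(/C=C/O[Si](C)(C)C(C)(C)C)C[C@]1(O[Si](C)(C)C(C)(C)C)C1=C(C)[C@@H](OCc2ccc(OC)cc2)C[C@@]1(O[Si](CC)(CC)CC)C(C)C
F2 | step 16 | 4α,10α-dihydroxy-2β-(PMB-oxy)-(5βH)-dauc-8-en-6-one | O=C1CC(C)=C[C@H](O)[C@@]2(C)[C@@H]1[C@](O)(C(C)C)C[C@@H]2OCc1ccc(OC)cc1
F3 | step 16 | 2β-(PMB-oxy)-(5βH)-dauc-8-ene-4α,6β,10α-triol | O[C@H]1CC(C)=C[C@H](O)[C@@]2(C)[C@@H]1[C@](O)(C(C)C)C[C@@H]2OCc1ccc(OC)cc1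
F4 | step 16 | 8α,9α-epoxy-2β-(PMB-oxy)-(5βH)-daucane-4α,6β,10α-triol | O[C@H]1C[C@]2(C)O[C@@H]2[C@H](O)[C@@]2(C)[C@@H]1[C@](O)(C(C)C)C[C@@H]2OCc1ccc(OC)cc1
F5 | step 21 | 10α-[2-(diethoxyphosphoryl)propanoyloxy]-8α,9α-epoxy-6β-tigloyloxy-2β-(PMB-oxy)-(5βH)-daucan-4α-ol | C/C=C(\C)C(=O)O[C@H]1C[C@]2(C)O[C@@H]2[C@H](OC(=O)C(C)P(=O)(OCC)OCC)[C@@]2(C)[C@@H]1[C@](O)(C(C)C)C[C@@H]2OCc1ccc(OC)cc1
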